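Remark on the chemistry: the target has no stereocentre; 9 is racemic and 12 is a mixture of diastereomers, and both lose their stereocentres within the route, so all SMILES are written without stereodescriptors.
Remark on the chemistry: where the same change takes place at both symmetric ends in one flask, only the intermediate changed at both ends is numbered.

Structural features

The target is a C2-symmetric benzophenone: two identical pentasubstituted benzene rings (ring A and ring B) are joined at C1 and C1' through one carbonyl carbon, C7. Going round each ring from C1, the substituents are OH at C2, CH3 at C3, OCH3 at C4, H at C5 and OCH3 at C6, a C-methylated phloroglucinol pattern in which only the oxygen between the carbonyl and the C-methyl is free. There is no stereocentre, and although four ortho substituents twist both rings out of the carbonyl plane there is no stable axis, so no stereochemical relationship has to be set. The fragile points are the electron-rich rings (C5-H is open to electrophiles and oxidants), the ortho methoxy groups (cleaved by Lewis acids through chelation to the carbonyl) and the 2-hydroxy-2'-alkoxybenzophenone motif, which can close to a xanthone under forcing acid or base. The real difficulty is regiochemical: the methyl must sit between two oxygens, the C2 oxygen must be told apart from the C4 and C6 oxygens, and a ketone flanked by four ortho substituents has to be made. The key step exploits the fact that C3(CH3)-C4(O)-C5(H)-C6(O) of each ring is a 1,3-dioxygenated diene with the methyl on one terminus, while C1-C2, with C7 on C1 and oxygen on C2, is one arm of an oxygenated diynone. A single two-armed dienophile centred on C7 can therefore deliver both rings.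

Logic of the disconnections

17 back to 15 (through 16). The bonds concerned are the two O-CH3 bonds at C2 and C2'. These oxygens are carried as methyl ethers on purpose: the C2 oxygen starts on an alkyne, and an alkynyl ether must survive the temperature of the ring-forming step. A benzyl group there would make the last step a hydrogenolysis and keep the C2 oxygen distinct from the start, but benzyl alkynyl ethers are prone to a [3,3] shift into the ring with ketene formation on mild warming, and alkyl groups with a beta hydrogen leave as alkenes by a retro-ene path. Methyl has neither exit and is the smallest group at a crowded bond-forming carbon. The demand is site selectivity: in each ring only the C2 methoxy may fall, which rests on its being the one methoxy that is both ortho to the carbonyl and flanked on both sides.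

15 back to 13 (through 14). The O-CH3 bonds at C4 and C4' are exchanged for O-Si bonds. The silyl groups are the trace of the enolate chemistry that fixes the double bonds of the diene. The gain is that 13 is the direct product of the ring-forming step. The demand is clean desilylation and O-methylation of phenols that are para to the ketone, acidic and unchelated.

13 back to 6 and two molecules of 11 (through 12): the key disconnection. The bonds cut are C1-C6 and C2-C3 of each ring, four C-C bonds in all, with a two-carbon bridge put back between C3 and C6. The cut divides each ring into a four-carbon unit that carries the 3-methyl, the 4- and 6-oxygens and H-5, and a two-carbon unit that carries C7 and the 2-oxygen; C7 ties two such alkynes into one symmetric dienophile. The gain is that both benzene rings and the crowded diaryl ketone disappear in one step, leaving a seven-carbon diynone and a monocyclic diene. The demands are four: the methyl-bearing diene terminus must bond to the oxygen-bearing alkyne carbon in both events, the alkynyl ether must outlast the heating, ethene and not a substituted alkene must be the fragment lost, and the second cycloaddition must proceed next to the first, crowded ring.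

6 back to 5. No skeletal bond is cut; C7 goes from ketone to carbinol, because the carbinol is what a formate ester gives with two acetylides. The demand is a neutral oxidant, since 5 and 6 are sensitive to acid and to nucleophiles.

5 back to 1 and 2 (through 3 and 4). Both C(sp)-C7 bonds are cut. 3 is generated from 1 by elimination with a lithium amide. This avoids handling a volatile free alkoxyacetylene, and it avoids the usual access to alkoxyacetylides from a chlorinated ethylene and strong base, which passes through an explosive, neurotoxic dichloroalkyne. The gain is two cheap commercial compounds. The demand is exact base stoichiometry and a buffered work-up.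

11 back to 9 (through 10). The O-Si bond is cut. Trapping the kinetic enolate places the methyl on the diene terminus by construction. The all-methoxy analogue of 11, which Birch reduction and conjugation of an aromatic ether would give in two steps and which would make step 6 unnecessary, is not the first choice. Conjugation delivers an equilibrium that contains the isomer with the methyl on the saturated bridge; that isomer has an unsubstituted diene terminus, should be the faster diene, and would expel propene, so that the C-methyl is lost. The demand is alpha-prime and not gamma deprotonation, and O- and not C-silylation.

9 back to 7 (through 8). The C-CH3 bond next to the ketone is cut. The gain is that 7 is commercial. The demand is monoalkylation at the alpha-prime carbon.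

Other disconnections considered

Alternative 1: The cut runs through C1-C2 and C5-C6 of each ring. C2 to C5 would come from 3-methoxy-4-methylcyclobut-2-en-1-one A2 (C2 as the future phenol carbon), and C1 and C6 from the two ynol ether arms of tert-butyl[(1,5-dimethoxypenta-1,4-diyn-3-yl)oxy]dimethylsilane A3, the silyl ether of 5. Heating should open A2 to a vinylketene, which would add to each alkyne in a [2+2] sense; four-electron ring opening, six-electron ring closure and tautomerisation (a Danheiser benzannulation run in two directions) would give bis(2-hydroxy-4,6-dimethoxy-3-methylphenyl)methyl tert-butyldimethylsilyl ether A1.
- In its favour: the C2 hydroxyl is born free and distinct from the four methyl ethers, which is better than the chosen plan, where a site-selective ether cleavage is needed. Benzannulation of cyclobutenones with alkoxyalkynes is an established reaction class, so on precedent it is also better than step 5. The ynol ethers react as ordinary electron-rich ketenophiles, not as deactivated dienophiles. The alkyne part costs the same, since A3 is one silylation away from 5.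
- Against it here: A2 is a sensitive four-membered ring that needs its own synthesis. The second annulation must take place beside a bulky new ring at an sp3 carbon. A1 is a doubly ortho-hydroxylated, very electron-rich benzhydryl silyl ether that would be expected to ionise to an ortho-quinone methide at benzannulation temperatures. C7 arrives one oxidation level too low, so desilylation and oxidation of a diaryl carbinol next to two free, oxidisable phenols must follow.
- Comparison: on structure the two plans are equal in convergence and use of symmetry; on mechanism the alternative is the better-founded one; on step economy they are about equal, because what the alternative saves in ether cleavage it spends on the late oxidation and on A2.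

Alternative 2: The cuts are four aryl C-O bonds (C4-O, C6-O, C4'-O, C6'-O), with the two C2-O bonds to be made afterwards. Bis(2,4,6-trifluoro-3-methylphenyl)methanone A4 would be treated with four equivalents of methoxide, the ketone activating every fluorine for addition-elimination, to give bis(2-fluoro-4,6-dimethoxy-3-methylphenyl)methanone A5. Hydroxide or a hydroxide surrogate would then have to replace the remaining fluorides.
- In its favour: every step is a known reaction type, the skeleton should be available in one or two steps from a simple fluoroarene, and the count (about four steps) is lower. On precedent and step economy this alternative is better than the chosen plan, and on convergence it is equal.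
- Against it here: the site selectivity rests on sterics alone. The para fluorides should go first, but the two ortho fluorides of each ring differ only by the neighbouring C-methyl, and each methoxy group introduced deactivates the ring, so the decisive third and fourth substitutions would be the slowest and least selective. Regioisomers of A5 would be hard to separate. The final exchange must occur at the most hindered position of an electron-rich ring, and as soon as one ring carries a 2-oxide it can displace the 2'-fluoride of the other ring intramolecularly, which is a standard way to xanthones.
- Comparison: in the chosen plan the position of every substituent is fixed by orbital polarisation in the cycloaddition and by chelation in the last step, which is the stronger regiochemical argument; the alternative is stronger on precedent and length.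

Alternative 3: The cut is at both aryl-C7 bonds, with C7 at the methylene level. Two molecules of the bromomagnesium phenoxide of 3,5-dimethoxy-2-methylphenol A7 would condense with one molecule of formaldehyde A8 in a non-coordinating solvent. The magnesium should hold the aldehyde, and then the derived ortho-quinone methide, next to the phenoxide oxygen, so that both new bonds form ortho to oxygen and give bis(2-hydroxy-4,6-dimethoxy-3-methylphenyl)methane A6, which would then be oxidised at C7.
- In its favour: both rings are bought intact with all three oxygens already differentiated, which is better than the chosen plan on structure. Metal-templated ortho-selective phenol-formaldehyde coupling is well known, so it is better on precedent. The sequence is shorter.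
- Against it here: A7 has a second, very nucleophilic position between its two methoxy groups and para to the phenoxide oxygen, so ortho selectivity depends wholly on the template. A7 needs one or two steps of its own. The oxidation of the crowded, electron-rich diarylmethane A6 to the ketone next to free ortho phenols is the weak point: common benzylic oxidants would be expected to pass through ortho-quinone methides or attack the rings, so protection, oxidation and deprotection are the likely price.
- Comparison: this alternative is equal in use of symmetry, better in precedent and, even with a protection detour, equal or better in step count. The chosen plan is better only in that C7 carries the ketone oxidation level from the start and no electron-rich arene has to face an oxidant.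

Key step: step 5

Step 1
Reactants: 1 2-chloro-1,1-dimethoxyethane (chloroacetaldehyde dimethyl acetal); 2 ethyl formate
Product: 5 1,5-dimethoxypenta-1,4-diyn-3-ol, via lithium methoxyacetylide 3 (not isolated), via 3-methoxyprop-2-ynal 4 (not isolated)
Conditions: LiNEt2 (from Et2NH and n-BuLi, 3.1 equiv per 1), THF, 0 °C; then 2 (0.45 equiv per 1), −78 to 0 °C; NaH2PO4/Na2HPO4 buffer, pH 7
Reagents that add atoms: none
Why: Three equivalents of lithium amide convert the chloroacetal into the lithium alkoxyacetylide by two eliminations (of methanol and of HCl) and a final deprotonation, so that neither free methoxyacetylene nor a chlorinated ethylene is handled; twofold 1,2-addition of the alkynyllithium to the formate ester (through ynal 4) is the standard route to symmetric dialkynyl carbinols, and the buffered work-up avoids the acid-induced Meyer-Schuster-type rearrangement of alkoxyethynyl carbinols.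

Step 2
Reactants: 5 1,5-dimethoxypenta-1,4-diyn-3-ol
Product: 6 1,5-dimethoxypenta-1,4-diyn-3-one
Conditions: MnO2 (activated, excess), CH2Cl2, 0 °C to rt; filtered and kept in solution
Reagents that add atoms: none
Why: Oxidation of a doubly propargylic alcohol with activated MnO2 is a neutral, heterogeneous reaction that alkynyl ethers tolerate; the cross-conjugated diynone should be kept cold, dilute and dry and used at once, since it is an electrophile and a small, energy-rich molecule.

Step 3
Reactants: 7 3-methoxycyclohex-2-en-1-one
Product: 9 3-methoxy-6-methylcyclohex-2-en-1-one (racemic), via lithium dienolate 8 (not isolated)
Conditions: LDA (LiN(i-Pr)2), THF, −78 °C; MeI, −78 °C to rt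
Reagents that add atoms: iodomethane (MeI), CI
Why: Stork-Danheiser alkylation: LDA removes the alpha-prime proton of the vinylogous ester under kinetic control and the cross-conjugated enolate 8 is C-methylated; the new stereocentre is formed racemic and is destroyed in step 4.

Step 4
Reactants: 9 3-methoxy-6-methylcyclohex-2-en-1-one
Product: 11 tert-butyl[(5-methoxy-2-methylcyclohexa-1,5-dien-1-yl)oxy]dimethylsilane (that is, 1-methoxy-4-methyl-3-(tert-butyldimethylsilyloxy)cyclohexa-1,3-diene), via methylated lithium dienolate 10 (not isolated)
Conditions: LDA, THF, −78 °C; TBSCl, DMPU, −78 °C to rt; non-aqueous work-up, distillation
Reagents that add atoms: tert-butyldimethylsilyl chloride (TBSCl), CC(C)(C)[Si](C)(C)Cl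
Why: Kinetic enolate trapping (silyl dienol ether formation): a second alpha-prime deprotonation, still much faster than removal of a gamma proton at −78 °C, and O-silylation with the hard silicon electrophile in the presence of DMPU give the 2-silyloxy diene with the methyl fixed on the diene terminus; no base or acid that could equilibrate the double bonds is present afterwards.

Step 5
Reactants: 6 1,5-dimethoxypenta-1,4-diyn-3-one; 11 tert-butyl[(5-methoxy-2-methylcyclohexa-1,5-dien-1-yl)oxy]dimethylsilane (two molecules react)
Product: 13 bis[4-(tert-butyldimethylsilyloxy)-2,6-dimethoxy-3-methylphenyl]methanone, via twofold bicyclo[2.2.2]octadiene cycloadduct 12 (not isolated)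
Conditions: 11 (3 equiv), BHT (cat.), mesitylene, pressure tube, 110 °C, then 150 °C
Reagents that add atoms: none
Why: Proposed new method: the closest known reaction type is the Alder-Rickert synthesis of resorcinol derivatives from 1-methoxy-3-silyloxy- or 1,3-dimethoxycyclohexa-1,3-dienes and alkynoates or alkynones, which here must accept a 3-alkoxy-substituted (push-pull) alkynone, twice. The diene HOMO is largest at the methyl-bearing terminus C4, onto which both oxygens donate, and the ynone LUMO is largest at the methoxy-bearing beta carbon (the carbon at which such ynones accept nucleophiles), so C4 should bond to the beta carbon and the methoxy-bearing terminus C1 to the alpha carbon, either in one very asynchronous [4+2] step or through an allenolate/oxocarbenium zwitterion that collapses. The bicyclo[2.2.2]octa-2,5-diene units of 12 then expel ethene by retro-[4+2] cleavage on further heating, and aromatisation makes the sequence irreversible. Each benzene ring is therefore closed by an intermolecular [4+2] cycloaddition that forms C1-C6 and C2-C3 at once, not by cyclisation of a chain, and the second alkyne reacts in the same way as the first. The bridgehead stereocentres of 12 are transient and vanish on aromatisation, so nothing has to control them and 13 is achiral. The step needs orientational selectivity, secured by the matched polarisation just described; retention of the C-methyl, secured because 11 is isomerically defined by its synthesis and 1,5-hydrogen shifts in cyclohexadienes are slow at these temperatures; and survival of the alkynyl ether until it has reacted, secured by the methyl group on the alkyne oxygen (no beta hydrogen for retro-ene loss of an alkene, no benzyl or allyl group for a [3,3] shift). The tert-butyldimethylsilyl group is chosen to disfavour silyl transfer to the allenolate oxygen should the addition be stepwise.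

Step 6
Reactants: 13 bis[4-(tert-butyldimethylsilyloxy)-2,6-dimethoxy-3-methylphenyl]methanone
Product: 15 bis(2,4,6-trimethoxy-3-methylphenyl)methanone, via dicesium bis-phenoxide 14 (not isolated)
Conditions: CsF, MeI, DMF, rt
Reagents that add atoms: iodomethane (MeI), CI
Why: One-pot fluoride desilylation and Williamson etherification: CsF cleaves the aryl silyl ethers, and the phenoxides, para to the ketone and free of hydrogen bonding, are O-methylated in the same flask; the hindered diaryl ketone and the other ethers are inert.

Step 7
Reactants: 15 bis(2,4,6-trimethoxy-3-methylphenyl)methanone
Product: 17 2,2'-dihydroxy-4,4',6,6'-tetramethoxy-3,3'-dimethylbenzophenone, via bis(dichloroboryl) ether 16 (not isolated)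
Conditions: BCl3 (3 equiv), CH2Cl2, −78 to 0 °C; then H2O
Reagents that add atoms: none
Why: Chelation-directed Lewis acid ether cleavage: BCl3 bound to the carbonyl oxygen removes the methyl of an ortho methoxy group through a six-membered boron chelate and is known to prefer methoxy groups that are flanked on both sides and twisted out of the ring plane; in each ring only the C2 methoxy is both, the C6 methoxy can lie in the plane and the C4 methoxy cannot chelate, and the aryloxyborane 16 is deactivated toward a second cleavage until water frees the hydrogen-bonded phenols.

Compound list

1 | 2-chloro-1,1-dimethoxyethane (chloroacetaldehyde dimethyl acetal) | COC(CCl)OC | starting material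
2 | ethyl formate | CCOC=O | starting material
3 | lithium methoxyacetylide, formed in the flask and not isolated | [Li+].[C-]#COC | intermediate
4 | 3-methoxyprop-2-ynal, formed in the flask and not isolated | COC#CC=O | intermediate
5 | 1,5-dimethoxypenta-1,4-diyn-3-ol | COC#CC(O)C#COC | intermediate
6 | 1,5-dimethoxypenta-1,4-diyn-3-one | COC#CC(=O)C#COC | intermediate
7 | 3-methoxycyclohex-2-en-1-one | COC1=CC(=O)CCC1 | starting material
8 | lithium 5-methoxycyclohexa-1,5-dien-1-olate, not isolated | [Li+].COC1=CC([O-])=CCC1 | intermediate
9 | 3-methoxy-6-methylcyclohex-2-en-1-one, racemic | COC1=CC(=O)C(C)CC1 | intermediate
10 | lithium 5-methoxy-2-methylcyclohexa-1,5-dien-1-olate, not isolated | [Li+].COC1=CC([O-])=C(C)CC1 | intermediate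
11 | tert-butyl[(5-methoxy-2-methylcyclohexa-1,5-dien-1-yl)oxy]dimethylsilane (1-methoxy-4-methyl-3-(tert-butyldimethylsilyloxy)cyclohexa-1,3-diene) | COC1=CC(O[Si](C)(C)C(C)(C)C)=C(C)CC1 | intermediate
12 | bis[5-(tert-butyldimethylsilyloxy)-1,3-dimethoxy-4-methylbicyclo[2.2.2]octa-2,5-dien-2-yl]methanone, mixture of diastereomers, not isolated | COC12C=C(O[Si](C)(C)C(C)(C)C)C(C)(CC1)C(OC)=C2C(=O)C1=C(OC)C2(C)CCC1(OC)C=C2O[Si](C)(C)C(C)(C)C | intermediate
13 | bis[4-(tert-butyldimethylsilyloxy)-2,6-dimethoxy-3-methylphenyl]methanone | COc1cc(O[Si](C)(C)C(C)(C)C)c(C)c(OC)c1C(=O)c1c(OC)cc(O[Si](C)(C)C(C)(C)C)c(C)c1OC | intermediate
14 | dicesium salt of bis(4-hydroxy-2,6-dimethoxy-3-methylphenyl)methanone, not isolated | [Cs+].[Cs+].COc1cc([O-])c(C)c(OC)c1C(=O)c1c(OC)cc([O-])c(C)c1OC | intermediate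
15 | bis(2,4,6-trimethoxy-3-methylphenyl)methanone | COc1cc(OC)c(C)c(OC)c1C(=O)c1c(OC)cc(OC)c(C)c1OC | intermediate
16 | bis[2-(dichloroboryloxy)-4,6-dimethoxy-3-methylphenyl]methanone (boron-carbonyl chelate), not isolated | COc1cc(OC)c(C(=O)c2c(OC)cc(OC)c(C)c2OB(Cl)Cl)c(OB(Cl)Cl)c1C | intermediate
17 | 2,2'-dihydroxy-4,4',6,6'-tetramethoxy-3,3'-dimethylbenzophenone | COc1cc(OC)c(C(=O)c2c(OC)cc(OC)c(C)c2O)c(O)c1C | target

Total step count: 7 steps. Longest linear sequence: 5 steps (7 to 9, 11, 13, 15 and 17; the branch from 1 through 5 and 6 joins at step 5 and has the same length).

Least certain steps

Step 5 (key step, proposed new method). The cycloaddition of a donor-substituted alkyne at a fully substituted diene terminus may be too slow, so that oligomerisation or hydration of the ynone and dimerisation or desilylation of the diene take over. The sequence may stall after the first annulation for steric reasons. Silyl transfer inside a zwitterionic intermediate may end the reaction at a conjugate adduct instead of ring closure. The fallback uses known chemistry only; it sets out from 2 and comes back at 15, so that steps 3 to 6 are bypassed and step 7 follows unchanged. Purchased 2,4,6-trimethoxytoluene F1 is lithiated with n-BuLi in THF at the ring position between two methoxy groups (directed ortho metalation) to give (2,4,6-trimethoxy-3-methylphenyl)lithium F2. Two equivalents of F2 add to 2, through 2,4,6-trimethoxy-3-methylbenzaldehyde F3 formed in the flask, to give bis(2,4,6-trimethoxy-3-methylphenyl)methanol F4. Oxidation of F4 with MnO2 or the Dess-Martin periodinane gives 15.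

Step 2. The small push-pull diynone may decompose during oxidation, filtration or concentration (hydration, addition of adventitious nucleophiles, oligomerisation), and one step earlier the alkoxyethynyl carbinol may rearrange to an unsaturated ester if the work-up turns acidic. The fallback changes the oxidation level of the one-carbon unit; it sets out from 1 and comes back at 6, bypassing 5. 3 is generated as in step 1 and added (two equivalents) to N,N'-dimethoxy-N,N'-dimethylurea F5. The first addition gives the Weinreb amide N,3-dimethoxy-N-methylprop-2-ynamide F6 in the flask, and the second gives, after hydrolysis of the chelated tetrahedral adduct, 6 directly, so that no carbinol and no oxidant are involved.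

Step 4. Gamma deprotonation or enolate equilibration would move the methyl from the diene terminus to the saturated bridge, and in step 5 this would lead to loss of propene and of the methyl group; C-silylation and hydrolysis of the dienol ether on isolation are further losses. The fallback replaces enolate chemistry by arene reduction; it sets out from 6, which is kept as the dienophile, and comes back at 15, bypassing 11 to 14. Purchased 2,4-dimethoxytoluene F7 is reduced (Li, liquid NH3, t-BuOH, THF) to 1,5-dimethoxy-2-methylcyclohexa-1,4-diene F8, which is conjugated with KOt-Bu in DMSO to 1,3-dimethoxy-4-methylcyclohexa-1,3-diene F9. F9 must be freed of its bridge-methyl isomer by careful fractional distillation before use. Heating F9 with 6 as in step 5 should give, through bis(1,3,5-trimethoxy-4-methylbicyclo[2.2.2]octa-2,5-dien-2-yl)methanone F10 and loss of ethene, 15 without a separate methylation step. This path is one step shorter, but it depends on complete removal of the diene isomer and still uses the untested cycloaddition.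

Step 7. Site selectivity between the two chelatable ortho methoxy groups of each ring may be incomplete, cleavage in the second ring may be slow once the carbonyl is held in the first chelate, or cleavage may go on to C6. The fallback replaces selective dealkylation by selective alkylation; it sets out from 15 and comes back at 17. Excess BBr3 in CH2Cl2 (−78 °C to rt) cleaves all six methyl ethers to bis(2,4,6-trihydroxy-3-methylphenyl)methanone F11. Partial methylation of F11 with four equivalents of dimethyl sulfate and K2CO3 in acetone should then methylate the unchelated C4 hydroxyls and the less hindered C6 hydroxyls, the C2 hydroxyl that is hydrogen-bonded to the carbonyl and buttressed by the C-methyl being the slowest, as is usual for acylphloroglucinols.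

Further compounds

F1 | step 5 | 2,4,6-trimethoxytoluene (1,3,5-trimethoxy-2-methylbenzene) | COc1cc(OC)c(C)c(OC)c1
F2 | step 5 | (2,4,6-trimethoxy-3-methylphenyl)lithium | [Li]c1c(OC)cc(OC)c(C)c1OC
F3 | step 5 | 2,4,6-trimethoxy-3-methylbenzaldehyde | COc1cc(OC)c(C=O)c(OC)c1C
F4 | step 5 | bis(2,4,6-trimethoxy-3-methylphenyl)methanol | COc1cc(OC)c(C(O)c2c(OC)cc(OC)c(C)c2OC)c(OC)c1C
F5 | step 2 | N,N'-dimethoxy-N,N'-dimethylurea | CON(C)C(=O)N(C)OC
F6 | step 2 | N,3-dimethoxy-N-methylprop-2-ynamide | CON(C)C(=O)C#COC
F7 | step 4 | 2,4-dimethoxytoluene | COc1ccc(C)c(OC)c1
F8 | step 4 | 1,5-dimethoxy-2-methylcyclohexa-1,4-diene | COC1=C(C)CC=C(OC)C1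
F9 | step 4 | 1,3-dimethoxy-4-methylcyclohexa-1,3-diene | COC1=CC(OC)=C(C)CC1
F10 | step 4 | bis(1,3,5-trimethoxy-4-methylbicyclo[2.2.2]octa-2,5-dien-2-yl)methanone | COC12C=C(OC)C(C)(CC1)C(OC)=C2C(=O)C1=C(OC)C2(C)CCC1(OC)C=C2OC
F11 | step 7 | bis(2,4,6-trihydroxy-3-methylphenyl)methanone | Cc1c(O)cc(O)c(C(=O)c2c(O)cc(O)c(C)c2O)c1O
A1 | alternative 1 | bis(2-hydroxy-4,6-dimethoxy-3-methylphenyl)methyl tert-butyldimethylsilyl ether | COc1cc(OC)c(C(O[Si](C)(C)C(C)(C)C)c2c(OC)cc(OC)c(C)c2O)c(O)c1C
A2 | alternative 1 | 3-methoxy-4-methylcyclobut-2-en-1-one (racemic) | COC1=CC(=O)C1C
A3 | alternative 1 | tert-butyl[(1,5-dimethoxypenta-1,4-diyn-3-yl)oxy]dimethylsilane | COC#CC(O[Si](C)(C)C(C)(C)C)C#COC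
A4 | alternative 2 | bis(2,4,6-trifluoro-3-methylphenyl)methanone | Cc1c(F)cc(F)c(C(=O)c2c(F)cc(F)c(C)c2F)c1F
A5 | alternative 2 | bis(2-fluoro-4,6-dimethoxy-3-methylphenyl)methanone | COc1cc(OC)c(C(=O)c2c(OC)cc(OC)c(C)c2F)c(F)c1C
A6 | alternative 3 | bis(2-hydroxy-4,6-dimethoxy-3-methylphenyl)methane | COc1cc(OC)c(Cc2c(OC)cc(OC)c(C)c2O)c(O)c1C
A7 | alternative 3 | 3,5-dimethoxy-2-methylphenol | COc1cc(O)c(C)c(OC)c1
A8 | alternative 3 | formaldehyde | C=O
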